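A drain of 0.293 h⁻¹ was my starting number, a reading from the south run: between 3.00 h and 6.00 h target rose by 18 percentage points over a mean c(intermediate) of 20.5%. The south run has the flask's loading of second catalyst, 4.4 mol%, and differs from the flask in coupling partner, 1.7 equiv against 1.10 equiv. I took the candidate step from intermediate to target as first order in coupling partner, so I scaled the reading to 0.189 h⁻¹ for the flask, a pseudo-first-order constant with coupling partner as charged.

| setting | north-east | north-west | south | flask |
|---|---|---|---|---|
| starting material | 0.20 M | 0.20 M | 0.20 M | 0.20 M |
| coupling partner | 1.1 equiv | 1.1 equiv | 1.7 equiv | 1.10 equiv |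
| free catalyst | 1 mol% | 1 mol% | 1 mol% | 1 mol% |
| second catalyst | 2.2 mol% | 3.3 mol% | 4.4 mol% | 4.4 mol% |
| remark | run made earlier | run made earlier | run made earlier |  |
| time |  |  |  | 8.0 h |

- north-east (time / h: intermediate / %, target / %): 0.833: 19, 0; 1.50: 24, 4; 3.00: 29, 5; 6.00: 32, 15
- north-west (time / h: intermediate / %, target / %): 0.833: 17, 2; 1.50: 27, 5; 3.00: 27, 5; 6.00: 31, 19
- south (time / h: intermediate / %, target / %): 0.833: 19, 1; 1.50: 20, 4; 3.00: 24, 11; 6.00: 17, 29

(standard deviation of a reading: 2 percentage points)

- for target the idle complex is counted in
- the earlier runs were read with a standard deviation of 2 percentage points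
- candidate steps: free catalyst + target <-> idle complex; coupling partner -> decomposition product; starting material + free catalyst -> free catalyst + intermediate; starting material <-> dormant form; coupling partner + second catalyst + intermediate -> second catalyst + target

- the moment within 8.0 h at which there is most intermediate
- the amount of intermediate, in percent of the starting material charged, at that time
- the first time at which intermediate reaches 13%, in the same percent

I then ran the flask in slow motion. In the first instants of the north-east run, intermediate and target together climbed at a fractional rate of 0.228 h⁻¹ on the charge up to 0.833 h, as starting material met free catalyst, while target read 0%. At that pace the flask would reach 13% at 0.570 h.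

In the middle the climb slowed. From 3.00 h to 6.00 h the same sum, averaged over the earlier runs, gained at 0.0467 h⁻¹, slower than the burst. I read this as starting material passing into the dormant form and paying out slowly, a feed shared by runs with the same charge of starting material and free catalyst.

For the flask, this feed divided by the drain gave 24.6%, and this is the balance level, the c(intermediate) at which intermediate is used as fast as it is made. Towards the end I expected c(intermediate) to near that level on the drain's half-life, 3.66 h, so I committed to a broad top about there.

The forecast gave 25% at 3 h and 13% at 0.45 h, “then a broad plateau near 25% around 3 h”. Its drain was 0.17 per hour against my 0.189 h⁻¹.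

    free catalyst + target ⇌ idle complex (K = 6.90 M⁻¹, k = 33.0 M⁻¹ h⁻¹)
    coupling partner → decomposition product (k = 6.20 × 10⁻⁵ h⁻¹)
    starting material + free catalyst → free catalyst + intermediate (k = 150 M⁻¹ h⁻¹)
    starting material ⇌ dormant form (K = 2.30, k = 0.580 h⁻¹)
    coupling partner + second catalyst + intermediate → second catalyst + target (k = 98.0 M⁻² h⁻¹)

The flask peaked at 25.8% at 3.55 h and reached 13% at 0.584 h. At 1.55 h it made intermediate 2.27 times faster than it used it up, and by 8.00 h that ratio stood at 0.791. The top lay 1.2 points above the balance level. For the neighbouring flask with 1.90 equiv of coupling partner, the balance level scales down to 14.3%, and that flask, after a highest c(intermediate) of 20.5%, held 13.1% at 8.00 h.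

All runs stem from a simulated flask with made-up constants; noise was put on by code.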